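**Strategy.** Ring A (C1–C5, C10) is traced back to an A-nor hydrindane in which C3 is bonded directly to C5. The C3 oxygen, the gem-dimethyl carbon C4 and the hindered C4–C5 bond together form a semipinacol retron. The key step, a silver-promoted 1,2-shift in a β-hydroxyalkyl selenide, inserts the CMe2 unit between C3 and C5 and turns the cyclopentanol into the 4,4-dimethyl-3-oxo ring A with retention at C5. The trans-hydrindanone precursor comes from cis-jasmone by enantioselective reduction, an Ireland–Claisen rearrangement that sets C9 and C10, and ring-closing metathesis. Sulfone alkylation with farnesyl bromide and a terminal allylic oxidation complete the chain.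

Key step: step 9

Remark: atom labels follow drimane/polypodane numbering (decalin C1–C10, C11 on C9, chain C12–C22, C30 the terminal hydroxymethyl carbon); "A-nor-13,14-dinordrimane" is that skeleton without C4 and its two methyls, with C3 bonded to C5; the C3 epimer of 18 and the C11 epimers of 26 need no control because both centres are erased in the following step.

Step 1
Reactants: 1 cis-jasmone
Product: 2 (1R)-3-methyl-2-[(2Z)-pent-2-en-1-yl]cyclopent-2-en-1-ol
Conditions: (S)-2-methyl-CBS-oxazaborolidine (0.15 equiv), catecholborane, toluene, −78 °C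
Reagents that add atoms: none
Why: Corey–Bakshi–Shibata reduction, in which the tetrasubstituted enone carbon acts as the large group so that the (S)-catalyst should deliver hydride to give the (R)-carbinol (the future C3–O bond, which later relays its chirality to C10); catecholborane leaves the side-chain alkene alone.

Step 2
Reactants: 2 (1R)-allylic alcohol; 3 3-methylbut-2-enoyl chloride
Product: 4 (1R)-3-methyl-2-[(2Z)-pent-2-en-1-yl]cyclopent-2-en-1-yl 3-methylbut-2-enoate
Conditions: pyridine, DMAP (cat.), CH2Cl2, 0 °C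
Reagents that add atoms: none
Why: Base-mediated acylation with nucleophilic catalysis esterifies the secondary allylic alcohol without ionising the allylic C–O bond, so the stereocentre is untouched.

Step 3
Reactants: 4 allylic senecioate
Product: 8 methyl (2S)-3-methyl-2-{(1R)-1-methyl-2-[(2Z)-pent-2-en-1-yl]cyclopent-2-en-1-yl}but-3-enoate, via silyl ketene acetal 5 (not isolated), via trimethylsilyl ester 6 (not isolated), via carboxylic acid 7 (not isolated)
Conditions: LiN(i-Pr)2, Me3SiCl, THF, −78 °C then 65 °C; 1 M HCl; then Me3SiCHN2, toluene/MeOH, 0 °C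
Reagents that add atoms: trimethylsilyldiazomethane C[Si](C)(C)C=[N+]=[N-]
Why: Ireland–Claisen rearrangement in which γ-deprotonation of the senecioate gives the (Z)-O-silyl dienolate, the suprafacial [3,3] shift transfers the C3–O chirality to the quaternary C10, a chair-like transition state should set the 9α-H configuration, and the crude acid is methylated.

Step 4
Reactants: 8 Claisen ester
Product: 9 methyl (3aR,4S)-3a,5-dimethyl-3,3a,4,7-tetrahydro-2H-indene-4-carboxylate (methyl A-nor-13,14-dinordrima-3(5),7-dien-11-oate)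
Conditions: second-generation Grubbs catalyst RuCl2(=CHPh)(PCy3)(H2IMes) (5 mol%), CH2Cl2, 40 °C
Reagents that add atoms: none
Why: Ring-closing metathesis between the pentenyl alkene and the isopropenyl group should close ring B as the trisubstituted C7=C8 alkene with loss of but-1-ene, while the trisubstituted cyclopentene is inert and no stereocentre changes.

Step 5
Reactants: 9 hydrindadiene ester
Product: 11 methyl 3α-hydroxy-A-nor-13,14-dinordrim-7-en-11-oate, via B-alkyl-9-borabicyclononane 10 (not isolated)
Conditions: 9-BBN, THF, 0 to 25 °C; then 30% H2O2, aq. NaOAc (buffer), 0 °C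
Reagents that add atoms: hydrogen peroxide OO
Why: Hydroboration–oxidation, in which 9-BBN reacts far faster with the cyclopentene than with the hindered cyclohexene and adds boron to C3 and hydrogen to C5 syn from the α face opposite the angular C10 methyl, which should set the trans ring fusion (5α-H).

Step 6
Reactants: 11 hydrindanol
Product: 12 methyl 3-oxo-A-nor-13,14-dinordrim-7-en-11-oate (trans-fused)
Conditions: Dess–Martin periodinane, NaHCO3 (buffer), CH2Cl2, 0 to 20 °C
Reagents that add atoms: none
Why: Dess–Martin oxidation under buffered, non-enolising conditions should give the cyclopentanone without epimerising the adjacent C5.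

Step 7
Reactants: 13 acetone; 14 dimethyl diselenide
Product: 16 2,2-bis(methylseleno)propane, via methaneselenol 15 (not isolated)
Conditions: H3PO2 (50% aq.), 40 °C, selenol taken up in CH2Cl2; then acetone, ZnCl2 (0.5 equiv), 20 °C
Reagents that add atoms: none
Why: Reduction of the diselenide to the selenol followed by Lewis-acid-catalysed selenoacetalisation of acetone (the selenium counterpart of thioacetal formation) gives the reagent precursor.

Step 8
Reactants: 12 trans-hydrindanone; 16 2,2-bis(methylseleno)propane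
Product: 18 methyl 3β-hydroxy-3α-[2-(methylseleno)propan-2-yl]-A-nor-13,14-dinordrim-7-en-11-oate, via 2-lithio-2-(methylseleno)propane 17 (not isolated)
Conditions: n-BuLi, THF, −78 °C; then 12, −78 °C; H2O
Reagents that add atoms: none
Why: Selenium–lithium exchange gives a weakly basic, strongly nucleophilic α-selenoalkyllithium that should add 1,2 to the ketone at −78 °C faster than it enolises C5 or attacks the hindered ester; attack is expected from the α face, but the new C3 centre is erased in step 9.

Step 9
Reactants: 18 β-hydroxyalkyl selenide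
Product: 19 methyl 3-oxodrim-7-en-11-oate
Conditions: AgBF4 on neutral Al2O3, CH2Cl2, 0 to 20 °C
Reagents that add atoms: none
Why: AgBF4 binds selenium and makes the methylseleno group a leaving group at the tertiary carbon that becomes C4; as the C4–Se bond ionises, the anti-periplanar ring bond C3–C5 shifts from C3 to C4 while the hydroxyl collapses to the C3 ketone. This is the selenium-based semipinacol ring enlargement of β-hydroxyalkyl selenides, a relative of the Tiffeneau–Demjanov rearrangement. No ring is closed: ring A grows from five to six members by a 1,2-alkyl shift that makes the C4–C5 bond and the quaternary gem-dimethyl carbon in one operation. No new stereocentre is formed; C5 migrates suprafacially with retention, so the 5α-H/10β-methyl trans fusion from step 5 is carried into the decalin. The step needs migration of C5 rather than C2, which should follow from the higher migratory aptitude of the more substituted carbon and from the rotamer that places selenium anti to the bulkiest C3 substituent; alumina takes up the acid released so that the C7=C8 alkene and the ester survive.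

Step 10
Reactants: 19 keto ester
Product: 20 drim-7-ene-3β,11-diol
Conditions: LiAlH4, THF, 0 °C
Reagents that add atoms: none
Why: LiAlH4 reduces the ester to the C11 carbinol and the 4,4-dimethyl ketone by axial hydride attack from the α face, away from the axial 4β- and 10β-methyl groups, which should give the equatorial 3β-hydroxyl (3S).

Step 11
Reactants: 20 diol
Product: 21 11-(phenylthio)drim-7-en-3β-ol
Conditions: PhSSPh, PBu3, pyridine, 20 to 60 °C
Reagents that add atoms: diphenyl disulfide c1ccc(cc1)SSc1ccccc1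
Why: Disulfide–phosphine (Mukaiyama–Hata) thioetherification by SN2 displacement of the alkoxyphosphonium should convert only the primary C11 hydroxyl, the neopentylic secondary 3β-hydroxyl being unreactive.

Step 12
Reactants: 21 sulfide
Product: 22 7α,8α-epoxy-11-(phenylsulfonyl)driman-3β-ol
Conditions: mCPBA (3.3 equiv), CH2Cl2/aq. NaHCO3 (buffer), 0 °C
Reagents that add atoms: 3-chloroperoxybenzoic acid OOC(=O)c1cccc(Cl)c1
Why: Peracid oxidation turns the sulfide into the sulfone and should epoxidise the trisubstituted alkene from the α face, opposite the axial C10 methyl, which fixes the configuration of the C8–O bond.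

Step 13
Reactants: 22 epoxy sulfone
Product: 23 11-(phenylsulfonyl)drimane-3β,8α-diol
Conditions: LiBHEt3, THF, 0 to 25 °C; H2O
Reagents that add atoms: none
Why: Hydride opening of the epoxide at the less substituted C7 should leave the tertiary 8α-hydroxyl with the 8β-methyl (8R), and the sulfone is inert to the borohydride.

Step 14
Reactants: 23 sulfone diol; 24 (2E,6E)-farnesyl bromide
Product: 26 11-(phenylsulfonyl)polypoda-13E,17E,21-triene-3β,8α-diol (C11 epimers), via trilithio sulfone 25 (not isolated)
Conditions: n-BuLi (3.1 equiv), THF/DMPU, −78 °C; then 24, −78 to −20 °C; H2O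
Reagents that add atoms: none
Why: Alkylation of the α-sulfonyl carbanion with the allylic bromide (SN2 at the primary carbon, alkene geometry untouched) should occur at carbon because the two hindered lithium alkoxides are far poorer nucleophiles.

Step 15
Reactants: 26 alkylated sulfone
Product: 27 polypoda-13E,17E,21-triene-3β,8α-diol
Conditions: Na(Hg) (6% Na), MeOH/THF, −20 to 0 °C
Reagents that add atoms: none
Why: Reductive desulfonylation by electron transfer cleaves the C11–S bond and removes the C11 centre, leaving the isolated alkenes and the hydroxyls untouched.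

Step 16
Reactants: 27 triene diol
Product: 28 (2S,4aS,5R,6R,8aR)-5-[(3E,7E,11E)-13-hydroxy-4,8,12-trimethyltrideca-3,7,11-trien-1-yl]-1,1,4a,6-tetramethyldecahydronaphthalene-2,6-diol (target)
Conditions: SeO2 (0.3 equiv), t-BuOOH, salicylic acid (0.1 equiv), CH2Cl2, 0 to 20 °C, stopped at partial conversion
Reagents that add atoms: selenium dioxide O=[Se]=O (catalytic oxygen relay); tert-butyl hydroperoxide CC(C)(C)OO
Why: Catalytic SeO2 allylic oxidation (ene reaction followed by a [2,3] shift) should attack the terminal isopropylidene group at its (E)-methyl, the most accessible site of the chain, to give the (E)-allylic alcohol.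

**Compound list**

1 | cis-jasmone, 3-methyl-2-[(2Z)-pent-2-en-1-yl]cyclopent-2-en-1-one | CC/C=C\CC1=C(C)CCC1=O | starting material
2 | (1R)-3-methyl-2-[(2Z)-pent-2-en-1-yl]cyclopent-2-en-1-ol | O[C@@H]1CCC(C)=C1C/C=C\CC | intermediate
3 | 3-methylbut-2-enoyl chloride | CC(C)=CC(Cl)=O | starting material
4 | (1R)-3-methyl-2-[(2Z)-pent-2-en-1-yl]cyclopent-2-en-1-yl 3-methylbut-2-enoate | CC(C)=CC(=O)O[C@@H]1CCC(C)=C1C/C=C\CC | intermediate
5 | (Z)-O-trimethylsilyl dienyl ketene acetal of 4 | CC(=C)/C=C(\O[Si](C)(C)C)O[C@@H]1CCC(C)=C1C/C=C\CC | intermediate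
6 | trimethylsilyl ester of acid 7 | C[Si](C)(C)OC(=O)[C@@H](C(C)=C)[C@@]1(C)CCC=C1C/C=C\CC | intermediate
7 | (2S)-3-methyl-2-{(1R)-1-methyl-2-[(2Z)-pent-2-en-1-yl]cyclopent-2-en-1-yl}but-3-enoic acid | OC(=O)[C@@H](C(C)=C)[C@@]1(C)CCC=C1C/C=C\CC | intermediate
8 | methyl (2S)-3-methyl-2-{(1R)-1-methyl-2-[(2Z)-pent-2-en-1-yl]cyclopent-2-en-1-yl}but-3-enoate | COC(=O)[C@@H](C(C)=C)[C@@]1(C)CCC=C1C/C=C\CC | intermediate
9 | methyl (3aR,4S)-3a,5-dimethyl-3,3a,4,7-tetrahydro-2H-indene-4-carboxylate (A-nor-13,14-dinordrima-3(5),7-dien-11-oate; 9α-H, 10β-CH3) | COC(=O)[C@@H]1[C@@]2(C)CCC=C2CC=C1C | intermediate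
10 | methyl 3α-(9-borabicyclo[3.3.1]nonan-9-yl)-A-nor-13,14-dinordrim-7-en-11-oate (5α-H) | COC(=O)[C@@H]1[C@@]2(C)CC[C@@H](B3C4CCCC3CCC4)[C@@H]2CC=C1C | intermediate
11 | methyl 3α-hydroxy-A-nor-13,14-dinordrim-7-en-11-oate (5α-H, 9α-H, 10β-CH3) | COC(=O)[C@@H]1[C@@]2(C)CC[C@@H](O)[C@@H]2CC=C1C | intermediate
12 | methyl 3-oxo-A-nor-13,14-dinordrim-7-en-11-oate (trans-hydrindanone, 5α-H) | COC(=O)[C@@H]1[C@@]2(C)CCC(=O)[C@@H]2CC=C1C | intermediate
13 | acetone | CC(C)=O | starting material
14 | dimethyl diselenide | C[Se][Se]C | starting material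
15 | methaneselenol | C[SeH] | intermediate
16 | 2,2-bis(methylseleno)propane | C[Se]C(C)(C)[Se]C | intermediate
17 | 2-lithio-2-(methylseleno)propane | [Li]C(C)(C)[Se]C | intermediate
18 | methyl 3β-hydroxy-3α-[2-(methylseleno)propan-2-yl]-A-nor-13,14-dinordrim-7-en-11-oate | COC(=O)[C@@H]1[C@@]2(C)CC[C@@](O)(C(C)(C)[Se]C)[C@@H]2CC=C1C | intermediate
19 | methyl 3-oxodrim-7-en-11-oate (5α-H, 9α-H, 10β-CH3) | COC(=O)[C@@H]1[C@@]2(C)CCC(=O)C(C)(C)[C@@H]2CC=C1C | intermediate
20 | drim-7-ene-3β,11-diol | OC[C@@H]1[C@@]2(C)CC[C@H](O)C(C)(C)[C@@H]2CC=C1C | intermediate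
21 | 11-(phenylthio)drim-7-en-3β-ol | c1ccc(cc1)SC[C@@H]1[C@@]2(C)CC[C@H](O)C(C)(C)[C@@H]2CC=C1C | intermediate
22 | 7α,8α-epoxy-11-(phenylsulfonyl)driman-3β-ol | O=S(=O)(c1ccccc1)C[C@@H]1[C@@]2(C)CC[C@H](O)C(C)(C)[C@@H]2C[C@H]3O[C@@]13C | intermediate
23 | 11-(phenylsulfonyl)drimane-3β,8α-diol | O=S(=O)(c1ccccc1)C[C@@H]1[C@@]2(C)CC[C@H](O)C(C)(C)[C@@H]2CC[C@@]1(C)O | intermediate
24 | (2E,6E)-farnesyl bromide | CC(C)=CCC/C(C)=C/CC/C(C)=C/CBr | starting material
25 | trilithio derivative of 23 (C11 carbanion, 3- and 8-alkoxides) | [Li]C(S(=O)(=O)c1ccccc1)[C@@H]1[C@@]2(C)CC[C@H](O[Li])C(C)(C)[C@@H]2CC[C@@]1(C)O[Li] | intermediate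
26 | 11-(phenylsulfonyl)polypoda-13E,17E,21-triene-3β,8α-diol (C11 epimers) | CC(C)=CCC/C(C)=C/CC/C(C)=C/CC(S(=O)(=O)c1ccccc1)[C@@H]1[C@@]2(C)CC[C@H](O)C(C)(C)[C@@H]2CC[C@@]1(C)O | intermediate
27 | polypoda-13E,17E,21-triene-3β,8α-diol | CC(C)=CCC/C(C)=C/CC/C(C)=C/CC[C@@H]1[C@@]2(C)CC[C@H](O)C(C)(C)[C@@H]2CC[C@@]1(C)O | intermediate
28 | (3S,5R,8R,9R,10S)-polypoda-13E,17E,21E-triene-3β,8α,30-triol | C/C(=C\CC/C(C)=C/CC/C(C)=C/CC[C@@H]1[C@@]2(C)CC[C@H](O)C(C)(C)[C@@H]2CC[C@@]1(C)O)CO | target

**Step count.** 16 steps in total (15 in the main line plus the reagent step 7). Longest linear sequence: 15 steps, from 1 to 28 (steps 1–6 and 8–16).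

**Steps most likely to fail**

Step 9 (key step). The silver-activated selenide may collapse by proton loss to the isopropenyl carbinol or by closure to the oxirane instead of undergoing the 1,2-shift, and migration of C2 may compete with that of C5. The fallback sets out from ketone 12 and comes back at diol 20. Isopropenylmagnesium bromide with CeCl3 (THF, −78 °C) should give methyl 3β-hydroxy-3α-(prop-1-en-2-yl)-A-nor-13,14-dinordrim-7-en-11-oate F1. Hydroxyl-directed epoxidation (VO(acac)2, t-BuOOH) should give the epoxy alcohol F2 and leave C7=C8 alone. BF3·OEt2 (CH2Cl2, −78 °C) should then trigger the epoxide-based semipinacol shift of C5 to give the hydroxymethyl ketone F3. I2/PPh3/imidazole should give the iodomethyl ketone F4, and LiAlH4 should reduce iodide, ketone and ester together to 20.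

Step 3. A boat-like transition state or the other ketene acetal geometry would invert C9, and crowding at the tetrasubstituted alkene may slow the shift. The fallback sets out from ester 4 and comes back at 9. The rearrangement and esterification are run as before, and the C9-epimeric ester F5 is carried through the metathesis of step 4 to the 9-epi hydrindadiene ester F6. LiN(i-Pr)2 (THF, −78 °C) should give the lithium dienolate F7, in which C9 is planar. Kinetic α-protonation (AcOH, −78 °C) from the face opposite the C10 methyl should then give 9.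

Step 16. Oxidation may also occur at the allylic positions of the two internal alkenes and may run on to the enal (poor site selectivity and over-oxidation). The fallback sets out from sulfone diol 23 and comes back at 28, with the oxygen installed before the coupling. Commercial (2E,6E)-farnesyl acetate is oxidised (SeO2 cat., t-BuOOH) to 12-hydroxyfarnesyl acetate F8, silylated (TBSCl, imidazole) to the silyl ether acetate F9, deacetylated (K2CO3, MeOH) to the allylic alcohol F10 and brominated (CBr4, PPh3) to the silyloxy farnesyl bromide F11. Alkylation of trianion 25 (from 23 as in step 14) with F11 should give the silyloxy sulfone F12, Na(Hg) the silyl ether F13, and Bu4NF the target 28.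

Further compounds

F1 | step 9 | methyl 3β-hydroxy-3α-(prop-1-en-2-yl)-A-nor-13,14-dinordrim-7-en-11-oate | COC(=O)[C@@H]1[C@@]2(C)CC[C@@](O)(C(C)=C)[C@@H]2CC=C1C
F2 | step 9 | methyl 3β-hydroxy-3α-(2-methyloxiran-2-yl)-A-nor-13,14-dinordrim-7-en-11-oate (oxirane epimers) | COC(=O)[C@@H]1[C@@]2(C)CC[C@@](O)(C3(C)CO3)[C@@H]2CC=C1C
F3 | step 9 | methyl 4-(hydroxymethyl)-4-methyl-3-oxo-13,14-dinordrim-7-en-11-oate (C4 epimers) | COC(=O)[C@@H]1[C@@]2(C)CCC(=O)C(C)(CO)[C@@H]2CC=C1C
F4 | step 9 | methyl 4-(iodomethyl)-4-methyl-3-oxo-13,14-dinordrim-7-en-11-oate (C4 epimers) | COC(=O)[C@@H]1[C@@]2(C)CCC(=O)C(C)(CI)[C@@H]2CC=C1C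
F5 | step 3 | methyl (2R)-3-methyl-2-{(1R)-1-methyl-2-[(2Z)-pent-2-en-1-yl]cyclopent-2-en-1-yl}but-3-enoate | COC(=O)[C@H](C(C)=C)[C@@]1(C)CCC=C1C/C=C\CC
F6 | step 3 | methyl (3aR,4R)-3a,5-dimethyl-3,3a,4,7-tetrahydro-2H-indene-4-carboxylate | COC(=O)[C@H]1[C@@]2(C)CCC=C2CC=C1C
F7 | step 3 | lithium dienolate of 9 | [Li]OC(OC)=C1[C@@]2(C)CCC=C2CC=C1C
F8 | step 16 | (2E,6E,10E)-12-hydroxy-3,7,11-trimethyldodeca-2,6,10-trien-1-yl acetate | OC/C(C)=C/CC/C(C)=C/CC/C(C)=C/COC(C)=O
F9 | step 16 | (2E,6E,10E)-12-(tert-butyldimethylsilyloxy)-3,7,11-trimethyldodeca-2,6,10-trien-1-yl acetate | CC(C)(C)[Si](C)(C)OC/C(C)=C/CC/C(C)=C/CC/C(C)=C/COC(C)=O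
F10 | step 16 | (2E,6E,10E)-12-(tert-butyldimethylsilyloxy)-3,7,11-trimethyldodeca-2,6,10-trien-1-ol | CC(C)(C)[Si](C)(C)OC/C(C)=C/CC/C(C)=C/CC/C(C)=C/CO
F11 | step 16 | (2E,6E,10E)-1-bromo-12-(tert-butyldimethylsilyloxy)-3,7,11-trimethyldodeca-2,6,10-triene | CC(C)(C)[Si](C)(C)OC/C(C)=C/CC/C(C)=C/CC/C(C)=C/CBr
F12 | step 16 | 30-(tert-butyldimethylsilyloxy)-11-(phenylsulfonyl)polypoda-13E,17E,21E-triene-3β,8α-diol (C11 epimers) | CC(C)(C)[Si](C)(C)OC/C(C)=C/CC/C(C)=C/CC/C(C)=C/CC(S(=O)(=O)c1ccccc1)[C@@H]1[C@@]2(C)CC[C@H](O)C(C)(C)[C@@H]2CC[C@@]1(C)O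
F13 | step 16 | 30-(tert-butyldimethylsilyloxy)polypoda-13E,17E,21E-triene-3β,8α-diol | CC(C)(C)[Si](C)(C)OC/C(C)=C/CC/C(C)=C/CC/C(C)=C/CC[C@@H]1[C@@]2(C)CC[C@H](O)C(C)(C)[C@@H]2CC[C@@]1(C)O
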